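## Structural features

The target is an acyclic 8,8'-linked lignan. A butane chain C7–C8–C8'–C7' carries ring A (3,4-dimethoxyphenyl) on C7, ring B (4-hydroxy-3-methoxyphenyl) on C7', a methyl group on each of C8 and C8', and an acetoxy group on C7. The two benzene rings are the only rings and are joined only through this chain. C7, C8 and C8' are three contiguous stereocentres, (7R,8S,8'R). In the zigzag drawn from ring A to ring B, the acetoxy group and both methyl groups lie on the same side (7,8-syn and 8,8'-syn). The frame without the C7 oxygen is (8R,8'R); the letter at C8 changes on oxidation only because C7 then outranks C8' in the CIP order. The fragile element is the secondary acetate at C7, benzylic and para to a methoxy group. Acid ionises it, and solvolysis, proton loss toward C8, or attack by C6' of ring B (closing a six-membered carbocycle) can follow. The free phenol of ring B is oxidisable and is the better acyl acceptor, so the final pattern (ester on the hindered secondary alcohol, none on the phenol) cannot be made by simple acylation. The skeleton is simple; the real difficulty is to put one oxygen on one of two nearly identical benzylic CH2 groups and to fix C7 relative to C8 in an open chain. The key step exploits two features: C7–H is para to the C4 methoxy group of ring A and is the most hydridic C–H bond once the C4' oxygen of ring B is acylated, and the adjacent stereocentre C8 differentiates the faces of the C7 cation.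

## Logic of the disconnections

20 from 19. The bond cut is the acyl–oxygen bond of the aryl acetate on ring B. The phenol cannot be free during a benzylic oxidation, and an acyloxy group is what makes ring B electronically different from ring A. The forward step must cleave an aryl ester and leave a secondary benzylic ester of the same acid untouched.

19 from 18. The C7–O bond is cut, and this carries the strategy. It removes the labile function and one stereocentre together and leaves a hydrocarbon frame with only the two methyl-bearing centres. The forward step must oxidise C7 and not C7', add the oxygen nucleophile to one face of the cation, close no ring, and stop at the acetate.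

18 from 16 through 17. Only bonds to the ring-B oxygen are cut (O–acetyl, O–benzyl). An aryl acetate would not survive the enolate and hydride steps that build the frame, and a benzyl ether does. The demand is a debenzylation that touches nothing else, which is easy because 16 has no other reducible group.

16 from 15, 14 and 13. The two methyl C–H bonds at C9 and C9' are traced back to C–O bonds, and these to the CH2–O and C=O carbons of a five-membered lactone. A trans-2,3-disubstituted lactone is a dependable template for the threo 8,8' pair, because the trans arrangement is favoured both kinetically and thermodynamically. The demand is a double deoxygenation of a 1,4-diol without ring closure to a cyclic ether.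

13 from 9 and 11, and 11 from 10. The C8'–C7' bond is cut. Ring B enters as a benzylic electrophile on the lactone enolate, trans to the substituent already present. This is convergent and sets C8' by substrate control. The demands are mono-alkylation and a freshly made electrophile.

9 from 7, 7 from 4 and 5, and 4 from 1 and 2. The C8–C8' bond is cut between the stereocentre and the acetate CH2, and the N–acyl bond to the auxiliary is cut last. This is the only point where absolute configuration is introduced. The auxiliary is recovered, and the new centre is β to the lactone carbonyl and therefore not epimerisable. The demands are face-selective alkylation and reduction of the imide in the presence of the tert-butyl ester.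

## Other disconnections considered

Alternative 1: The C8–C8' bond is cut symmetrically.
- Forward key step: the lithium Z-enolate of propionyl imide A1 is oxidised by CuCl2 (divalent copper), and two α-carbonyl radicals combine to bis-imide A2 with both methyl stereocentres.
- Continuation: reduction gives the C2-symmetric diol A3. Its two ends are then activated and arylated one after the other, first with a ring-A and then a ring-B aryl Grignard reagent under copper catalysis. This reaches 16, and steps 9–11 follow unchanged.
- In favour: the central bond and both stereocentres form in one step, already at the methyl oxidation level. No lactone and no carbinol-to-methyl reduction is needed. The first arylation of A3 raises no regiochemical question.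
- Against: each radical centre is controlled separately by its own auxiliary. With a substituent as small as methyl, the discrimination between the (S,S), meso-type and (R,R) coupling modes is expected to be modest. Mono-activation of A3 is statistical. Two sp3–sp2 couplings at β-branched primary carbons with electron-rich aryl nucleophiles are required.
- Comparison: on structure it converges on 16, so it is the equal of the chosen plan on the C7 question, which remains the late oxidation. On mechanism the chosen plan (two polar enolate alkylations, each with a well-understood control element) is the more predictable. On step economy the alternative is better, about six steps to 16 against eight, provided the coupling is selective.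

Alternative 2: The C8–C9 and C8'–C9' bonds are cut together, the two methyl groups being hidden as the CH2–S–CH2 bridge of a thiolane.
- Forward key step: the thiocarbonyl ylide released from A4 by CsF adds across the E alkene of enoyl sultam A5 to give the trans-thiolane A6.
- Continuation: the sultam is exchanged for ring A (acyl to aryl ketone), Raney Ni cleaves both C–S bonds to unveil the methyl groups, and the C7 carbonyl is reduced and acetylated.
- In favour: the cycloaddition is suprafacial, so the E geometry becomes the trans ring and hence the threo 8,8' pair. The acyl carbon is C7 and already oxidised. No C–H oxidation and no choice between C7 and C7' arises, and on site selectivity this is better than the chosen plan.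
- Against: the γ-CH2 of A5 is both benzylic and allylic, so under basic fluoride the alkene may drift into conjugation with ring B. Face selectivity rests on one shielding element against a small, reactive dipole. Raney Ni also cleaves benzyl ethers and benzylic C–O bonds, which fixes the order of events and costs protecting-group steps. Hydride addition to the C7 ketone under Felkin–Anh control is expected to favour the 7,8-anti alcohol, the epimer of what is needed, so reagent control or an inversion would be required.
- Comparison: on structure it is the equal of the chosen plan for C8 and C8' and better on which carbon is oxidised. On mechanism it is weaker for C7 configuration, because carbonyl reduction opposes the target while cation capture favours it. On step economy it is about equal or somewhat longer.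

Alternative 3: The C8–H and C8'–H bonds are cut.
- Forward key step: in furanone A7, C7 is the ring carbon that carries ring A and the ring oxygen, and C8=C8' is the tetrasubstituted alkene. Hydrogenation over Rh/Al2O3 from the face opposite ring A gives the all-cis butanolide A8. Its three centres map one to one onto the all-syn C7, C8, C8' array.
- Continuation: the lactone carbonyl (C9') is taken down to methyl, the C7 hydroxyl is acetylated and the silyl ether is removed.
- In favour: all three relative configurations come from one stereocentre through a cyclic template. Cis delivery of hydrogen to one face of a five-membered ring is a more secure control element than acyclic cation capture, so on C7 stereocontrol this is better than the chosen plan. The C7–O bond is present from the start.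
- Against: a tetrasubstituted alkene needs forcing hydrogenation, under which the benzylic (in A7 also allylic) C–O bond may undergo hydrogenolysis and ring A may be partly saturated. The C5–H of A7 is benzylic and γ to the carbonyl, so vinylogous enolisation would erase the only stereocentre. A8 is the most crowded isomer and is epimerisable at C8'. After lactone reduction the C7 hydroxyl is well placed to displace an activated C9' and close a five-membered ether. Enantioselective access to A7 needs its own steps.
- Comparison: on structure it is the equal or better for C7. On mechanism it is more secure for configuration but less secure for chemoselectivity. On step economy it is roughly equal.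

Key step: step 10

Remarks on the chemistry.
- Compounds 16–18 are (8R,8'R) and 19–20 are (7R,8S,8'R). The change of letter at C8 is a CIP effect only; no centre is inverted, and the structures needed no correction.
- The frame 18 is reached through a lactone template and not by double hydrogenation of a diene. The lactone fixes the 8,8' relationship by substrate control, whereas the diene route would need correct geometry of two trisubstituted alkenes and catalyst control over two centres at once.
- Acetyl is kept as the ring-B group of 18. In acetic acid it is the one acyl group whose exchange with solvent is degenerate, and an aryl acetate is cleaved by an amine far faster than a hindered alkyl acetate.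
- Assumption: 1, 2, 5 and 10 are taken as commercial. 11 is made fresh because such benzylic bromides store poorly.

## Route

Step 1
Reactants: 1 3-(3,4-dimethoxyphenyl)propanoic acid; 2 (4S)-4-benzyl-1,3-oxazolidin-2-one
Product: 4 (4S)-4-benzyl-3-[3-(3,4-dimethoxyphenyl)propanoyl]-1,3-oxazolidin-2-one, via mixed pivalic anhydride 3 (not isolated)
Conditions: t-BuCOCl, Et3N, THF, −20 °C; then 2, LiCl, −20 °C to rt
Reagents that add atoms: none
Why: N-acylation through a mixed anhydride; the LiCl-activated, Et3N-deprotonated oxazolidinone attacks the less hindered carbonyl of 3. No stereocentre is formed.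

Step 2
Reactants: 4 (4S)-4-benzyl-3-[3-(3,4-dimethoxyphenyl)propanoyl]-1,3-oxazolidin-2-one; 5 tert-butyl bromoacetate
Product: 7 tert-butyl (3R)-3-{[(4S)-4-benzyl-2-oxo-1,3-oxazolidin-3-yl]carbonyl}-4-(3,4-dimethoxyphenyl)butanoate, via sodium Z-enolate 6 (not isolated)
Conditions: NaN(SiMe3)2, THF, −78 °C; then 5, −78 to −40 °C
Reagents that add atoms: none
Why: Evans asymmetric alkylation; the chelated Z-enolate 6 is alkylated on the face away from the benzyl group of the auxiliary, which sets the future C8 as R.

Step 3
Reactants: 7 tert-butyl (3R)-3-{[(4S)-4-benzyl-2-oxo-1,3-oxazolidin-3-yl]carbonyl}-4-(3,4-dimethoxyphenyl)butanoate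
Product: 9 (4R)-4-(3,4-dimethoxybenzyl)oxolan-2-one, via hydroxy ester 8 (not isolated)
Conditions: LiBH4, MeOH (1 equiv), THF, 0 °C; work-up; then CF3CO2H, CH2Cl2, rt
Reagents that add atoms: none
Why: Chemoselective hydride reduction of the activated imide carbonyl (faster than the tert-butyl ester) releases auxiliary 2; acid then cleaves the tert-butyl ester and the γ-hydroxy acid lactonises. The stereocentre is not enolisable and is untouched.

Step 4
Reactants: 10 [4-(benzyloxy)-3-methoxyphenyl]methanol
Product: 11 1-(benzyloxy)-4-(bromomethyl)-2-methoxybenzene
Conditions: PBr3, Et2O, 0 °C; used at once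
Reagents that add atoms: phosphorus tribromide, BrP(Br)Br
Why: Bromination of an electron-rich benzylic alcohol through its bromophosphite; the benzyl aryl ether is inert to these conditions.

Step 5
Reactants: 9 (4R)-4-(3,4-dimethoxybenzyl)oxolan-2-one; 11 1-(benzyloxy)-4-(bromomethyl)-2-methoxybenzene
Product: 13 (3R,4R)-3-[4-(benzyloxy)-3-methoxybenzyl]-4-(3,4-dimethoxybenzyl)oxolan-2-one, via lithium enolate 12 (not isolated)
Conditions: LiN(SiMe3)2, THF, −78 °C; then 11, DMPU, −78 to −30 °C
Reagents that add atoms: none
Why: Alkylation of a γ-butyrolactone enolate; the C4 substituent shields one face, so the electrophile enters trans and sets C8' as R by substrate control. This is the standard entry to trans-dibenzylbutyrolactones.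

Step 6
Reactants: 13 (3R,4R)-3-[4-(benzyloxy)-3-methoxybenzyl]-4-(3,4-dimethoxybenzyl)oxolan-2-one
Product: 14 (2R,3R)-2-[4-(benzyloxy)-3-methoxybenzyl]-3-(3,4-dimethoxybenzyl)butane-1,4-diol
Conditions: LiAlH4, THF, 0 °C to rt
Reagents that add atoms: none
Why: Hydride reduction of the lactone to the 1,4-diol; no stereocentre is involved, and C8' is no longer enolisable afterwards.

Step 7
Reactants: 14 (2R,3R)-2-[4-(benzyloxy)-3-methoxybenzyl]-3-(3,4-dimethoxybenzyl)butane-1,4-diol
Product: 15 (2R,3R)-2-[4-(benzyloxy)-3-methoxybenzyl]-3-(3,4-dimethoxybenzyl)butane-1,4-diyl dimethanesulfonate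
Conditions: MsCl (excess), Et3N, CH2Cl2, −10 to 0 °C
Reagents that add atoms: methanesulfonyl chloride, CS(=O)(=O)Cl
Why: Sulfonylation of both primary alcohols (through sulfene); it is run cold and fast with excess reagent so that a monomesylate has no time to close to the cyclic ether.

Step 8
Reactants: 15 (2R,3R)-2-[4-(benzyloxy)-3-methoxybenzyl]-3-(3,4-dimethoxybenzyl)butane-1,4-diyl dimethanesulfonate
Product: 16 1-(benzyloxy)-4-[(2R,3R)-4-(3,4-dimethoxyphenyl)-2,3-dimethylbutyl]-2-methoxybenzene
Conditions: LiEt3BH, THF, 0 °C to rt
Reagents that add atoms: none
Why: SN2 displacement of primary sulfonates by a strongly nucleophilic hydride turns both CH2OMs groups into methyl groups; the stereocentres are spectators and the compound becomes (8R,8'R).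

Step 9
Reactants: 16 1-(benzyloxy)-4-[(2R,3R)-4-(3,4-dimethoxyphenyl)-2,3-dimethylbutyl]-2-methoxybenzene
Product: 18 4-[(2R,3R)-4-(3,4-dimethoxyphenyl)-2,3-dimethylbutyl]-2-methoxyphenyl acetate, via free phenol 17 (not isolated)
Conditions: H2 (1 atm), Pd/C, EtOAc, rt; filter; then Ac2O, pyridine, 4-(dimethylamino)pyridine (cat.), rt
Reagents that add atoms: acetic anhydride, CC(=O)OC(C)=O
Why: Catalytic hydrogenolysis of the benzyl aryl ether, then O-acetylation of the phenol in the filtrate; 16 has no other reducible group. The acetyl group makes ring B the electron-poorer ring for step 10.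

Step 10
Reactants: 18 4-[(2R,3R)-4-(3,4-dimethoxyphenyl)-2,3-dimethylbutyl]-2-methoxyphenyl acetate
Product: 19 (1R,2S,3R)-4-(4-acetoxy-3-methoxyphenyl)-1-(3,4-dimethoxyphenyl)-2,3-dimethylbutyl acetate
Conditions: DDQ (1.2–1.5 equiv), anhydrous AcOH, 4 Å molecular sieves, 20 °C, dark
Reagents that add atoms: acetic acid, CC(=O)O
Why: DDQ forms a charge-transfer complex with the electron-richer ring A and removes hydride from C7–H, para to the C4 methoxy group, giving a benzylic cation that is in effect a para-quinone-methide oxocarbenium ion; the solvent acetic acid adds to C7 and forms the C7–O bond. The closest known reaction type is the DDQ-mediated benzylic acetoxylation of para-alkoxy alkylarenes in acetic acid, together with A(1,3)-controlled substitution of α-branched benzylic cations; no ring is closed. The one new stereocentre, C7, is controlled by C8: in the planar cation C8–H lies in the arene plane toward the ortho hydrogen, so the C8 methyl and the C8' branch sit on opposite faces, and acetic acid enters on the methyl face, anti to the larger C8' branch, to give 7R (7,8-syn). Site selectivity between C7 and C7' is needed and is secured by the group para to each benzylic carbon: methoxy on ring A against the much weaker donor acetoxy on ring B. Chemoselectivity against Friedel–Crafts attack of C6' of ring B on C7 is secured by the acetoxy group meta to C6', the absence of strong acid and the large excess of the oxygen nucleophile. Over-oxidation is held back because the acetoxy group on C7 makes the remaining C7–H far less hydridic, and exclusion of water prevents the alcohol and hence the ketone. The reaction is stopped once 18 is consumed so that re-ionisation of 19 cannot erode the kinetic preference.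

Step 11
Reactants: 19 (1R,2S,3R)-4-(4-acetoxy-3-methoxyphenyl)-1-(3,4-dimethoxyphenyl)-2,3-dimethylbutyl acetate
Product: 20 (1R,2S,3R)-1-(3,4-dimethoxyphenyl)-4-(4-hydroxy-3-methoxyphenyl)-2,3-dimethylbutyl acetate
Conditions: pyrrolidine (2–3 equiv), CH2Cl2, 0 °C to rt
Reagents that add atoms: none
Why: Chemoselective aminolysis; the aryl ester (phenoxide leaving group) acylates the secondary amine while the hindered secondary alkyl acetate does not. With no acid and no protic solvent the benzylic acetate should neither ionise nor migrate.

## Compound list

1 | 3-(3,4-dimethoxyphenyl)propanoic acid | COc1ccc(CCC(=O)O)cc1OC | starting material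
2 | (4S)-4-benzyl-1,3-oxazolidin-2-one | O=C1N[C@@H](Cc2ccccc2)CO1 | starting material
3 | 3-(3,4-dimethoxyphenyl)propanoic pivalic anhydride | COc1ccc(CCC(=O)OC(=O)C(C)(C)C)cc1OC | intermediate
4 | (4S)-4-benzyl-3-[3-(3,4-dimethoxyphenyl)propanoyl]-1,3-oxazolidin-2-one | COc1ccc(CCC(=O)N2[C@@H](Cc3ccccc3)COC2=O)cc1OC | intermediate
5 | tert-butyl bromoacetate | BrCC(=O)OC(C)(C)C | starting material
6 | sodium Z-enolate of 4 | COc1ccc(C/C=C(\[O-])N2[C@@H](Cc3ccccc3)COC2=O)cc1OC.[Na+] | intermediate
7 | tert-butyl (3R)-3-{[(4S)-4-benzyl-2-oxo-1,3-oxazolidin-3-yl]carbonyl}-4-(3,4-dimethoxyphenyl)butanoate | COc1ccc(C[C@H](CC(=O)OC(C)(C)C)C(=O)N2[C@@H](Cc3ccccc3)COC2=O)cc1OC | intermediate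
8 | tert-butyl (3R)-4-(3,4-dimethoxyphenyl)-3-(hydroxymethyl)butanoate | COc1ccc(C[C@H](CC(=O)OC(C)(C)C)CO)cc1OC | intermediate
9 | (4R)-4-(3,4-dimethoxybenzyl)oxolan-2-one | O=C1OC[C@H](Cc2ccc(OC)c(OC)c2)C1 | intermediate
10 | [4-(benzyloxy)-3-methoxyphenyl]methanol | COc1cc(CO)ccc1OCc1ccccc1 | starting material
11 | 1-(benzyloxy)-4-(bromomethyl)-2-methoxybenzene | COc1cc(CBr)ccc1OCc1ccccc1 | intermediate
12 | lithium (4R)-4-(3,4-dimethoxybenzyl)-4,5-dihydrofuran-2-olate | [Li+].[O-]C1=C[C@@H](Cc2ccc(OC)c(OC)c2)CO1 | intermediate
13 | (3R,4R)-3-[4-(benzyloxy)-3-methoxybenzyl]-4-(3,4-dimethoxybenzyl)oxolan-2-one | O=C1OC[C@H](Cc2ccc(OC)c(OC)c2)[C@H]1Cc1ccc(OCc2ccccc2)c(OC)c1 | intermediate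
14 | (2R,3R)-2-[4-(benzyloxy)-3-methoxybenzyl]-3-(3,4-dimethoxybenzyl)butane-1,4-diol | COc1cc(C[C@@H](CO)[C@H](CO)Cc2ccc(OC)c(OC)c2)ccc1OCc1ccccc1 | intermediate
15 | (2R,3R)-2-[4-(benzyloxy)-3-methoxybenzyl]-3-(3,4-dimethoxybenzyl)butane-1,4-diyl dimethanesulfonate | COc1cc(C[C@@H](COS(C)(=O)=O)[C@H](COS(C)(=O)=O)Cc2ccc(OC)c(OC)c2)ccc1OCc1ccccc1 | intermediate
16 | 1-(benzyloxy)-4-[(2R,3R)-4-(3,4-dimethoxyphenyl)-2,3-dimethylbutyl]-2-methoxybenzene | COc1cc(C[C@@H](C)[C@H](C)Cc2ccc(OC)c(OC)c2)ccc1OCc1ccccc1 | intermediate
17 | 4-[(2R,3R)-4-(3,4-dimethoxyphenyl)-2,3-dimethylbutyl]-2-methoxyphenol | COc1cc(C[C@@H](C)[C@H](C)Cc2ccc(OC)c(OC)c2)ccc1O | intermediate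
18 | 4-[(2R,3R)-4-(3,4-dimethoxyphenyl)-2,3-dimethylbutyl]-2-methoxyphenyl acetate | COc1cc(C[C@@H](C)[C@H](C)Cc2ccc(OC)c(OC)c2)ccc1OC(C)=O | intermediate
19 | (1R,2S,3R)-4-(4-acetoxy-3-methoxyphenyl)-1-(3,4-dimethoxyphenyl)-2,3-dimethylbutyl acetate | COc1cc(C[C@@H](C)[C@H](C)[C@@H](OC(C)=O)c2ccc(OC)c(OC)c2)ccc1OC(C)=O | intermediate
20 | (1R,2S,3R)-1-(3,4-dimethoxyphenyl)-4-(4-hydroxy-3-methoxyphenyl)-2,3-dimethylbutyl acetate | COc1cc(C[C@@H](C)[C@H](C)[C@@H](OC(C)=O)c2ccc(OC)c(OC)c2)ccc1O | target

## Step count and least certain steps

Total number of steps: 11. Longest linear sequence: 10 (steps 1, 2, 3, 5, 6, 7, 8, 9, 10, 11); step 4 is a one-step branch.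

Step 10 (key step). The most likely failure is weak face discrimination at the cation, because methyl and the C8' branch differ only moderately in size, followed by erosion of the kinetic preference through re-ionisation of the product in the acidic medium. Intramolecular Friedel–Crafts alkylation by ring B and further oxidation at C7 (if water enters) are the other risks. The fallback changes from cation capture to carbonyl reduction and sets out from 18. The same methylene is oxidised with excess DDQ in wet 1,4-dioxane to 4-[(2R,3S)-4-(3,4-dimethoxyphenyl)-2,3-dimethyl-4-oxobutyl]-2-methoxyphenyl acetate F1. The ketone is reduced under reagent control with BH3·SMe2 and the B-methyl diphenylprolinol oxazaborolidine (Corey–Bakshi–Shibata reduction, ring A as the large group), used as whichever enantiomer delivers the 7R alcohol 4-[(2R,3S,4R)-4-(3,4-dimethoxyphenyl)-4-hydroxy-2,3-dimethylbutyl]-2-methoxyphenyl acetate F2. Reagent control is needed because the Felkin–Anh preference of the substrate points to the C7 epimer. Acetylation (Ac2O, pyridine, 4-(dimethylamino)pyridine) brings the material back to the route at 19.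

Step 5. The risks are proton transfer between product and enolate (leading to a second alkylation or loss of the trans preference) and decay of the labile benzylic electrophile before it reacts. The fallback sets out from 9 (through 12) and replaces alkylation by an aldol addition to 4-(benzyloxy)-3-methoxybenzaldehyde F3. This should give the trans-configured hydroxy lactone (3S,4R)-3-{[4-(benzyloxy)-3-methoxyphenyl](hydroxy)methyl}-4-(3,4-dimethoxybenzyl)oxolan-2-one F4. Hydrogenolysis (H2, Pd/C, AcOH, trace HClO4) removes the benzylic hydroxyl and the benzyl ether to give (3R,4R)-4-(3,4-dimethoxybenzyl)-3-(4-hydroxy-3-methoxybenzyl)oxolan-2-one F5. F5 is the natural lactone (−)-arctigenin, so commercial material can also serve as a relay point. Re-benzylation (BnBr, K2CO3, acetone) returns to the route at 13.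

Step 8. The risk is hydride attack at sulfur instead of carbon, which frees an alkoxide that can displace the second sulfonate intramolecularly, or a sluggish second displacement at the β-branched carbon. The fallback changes from polar displacement to radical reduction and sets out from 15. Exchange with NaI in butan-2-one at reflux gives 1-(benzyloxy)-4-[(2R,3R)-2,3-bis(iodomethyl)-4-(3,4-dimethoxyphenyl)butyl]-2-methoxybenzene F6. Reduction with Bu3SnH and azobisisobutyronitrile in toluene at 80 °C returns to the route at 16.

Step 11. The risk is incomplete discrimination between the two esters, either loss of the benzylic acetate by ionisation or acyl transfer toward the liberated phenoxide. The fallback replaces acyl cleavage by an orthogonal protecting group and sets out from 17. Allyl chloroformate and pyridine give 4-[(2R,3R)-4-(3,4-dimethoxyphenyl)-2,3-dimethylbutyl]-2-methoxyphenyl prop-2-en-1-yl carbonate F7. Oxidation as in step 10 (DDQ, AcOH) should give (1R,2S,3R)-1-(3,4-dimethoxyphenyl)-4-{3-methoxy-4-[(prop-2-en-1-yloxy)carbonyloxy]phenyl}-2,3-dimethylbutyl acetate F8. Deallylation with Pd(PPh3)4 (zerovalent palladium) and morpholine in THF at rt leaves the benzylic acetate alone and arrives at 20.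

## Further compounds

F1 | step 10 | 4-[(2R,3S)-4-(3,4-dimethoxyphenyl)-2,3-dimethyl-4-oxobutyl]-2-methoxyphenyl acetate | COc1cc(C[C@@H](C)[C@H](C)C(=O)c2ccc(OC)c(OC)c2)ccc1OC(C)=O
F2 | step 10 | 4-[(2R,3S,4R)-4-(3,4-dimethoxyphenyl)-4-hydroxy-2,3-dimethylbutyl]-2-methoxyphenyl acetate | COc1cc(C[C@@H](C)[C@H](C)[C@@H](O)c2ccc(OC)c(OC)c2)ccc1OC(C)=O
F3 | step 5 | 4-(benzyloxy)-3-methoxybenzaldehyde | COc1cc(C=O)ccc1OCc1ccccc1
F4 | step 5 | (3S,4R)-3-{[4-(benzyloxy)-3-methoxyphenyl](hydroxy)methyl}-4-(3,4-dimethoxybenzyl)oxolan-2-one (carbinol epimers) | O=C1OC[C@H](Cc2ccc(OC)c(OC)c2)[C@H]1C(O)c1ccc(OCc2ccccc2)c(OC)c1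
F5 | step 5 | (3R,4R)-4-(3,4-dimethoxybenzyl)-3-(4-hydroxy-3-methoxybenzyl)oxolan-2-one | O=C1OC[C@H](Cc2ccc(OC)c(OC)c2)[C@H]1Cc1ccc(O)c(OC)c1
F6 | step 8 | 1-(benzyloxy)-4-[(2R,3R)-2,3-bis(iodomethyl)-4-(3,4-dimethoxyphenyl)butyl]-2-methoxybenzene | COc1cc(C[C@@H](CI)[C@H](CI)Cc2ccc(OC)c(OC)c2)ccc1OCc1ccccc1
F7 | step 11 | 4-[(2R,3R)-4-(3,4-dimethoxyphenyl)-2,3-dimethylbutyl]-2-methoxyphenyl prop-2-en-1-yl carbonate | COc1cc(C[C@@H](C)[C@H](C)Cc2ccc(OC)c(OC)c2)ccc1OC(=O)OCC=C
F8 | step 11 | (1R,2S,3R)-1-(3,4-dimethoxyphenyl)-4-{3-methoxy-4-[(prop-2-en-1-yloxy)carbonyloxy]phenyl}-2,3-dimethylbutyl acetate | COc1cc(C[C@@H](C)[C@H](C)[C@@H](OC(C)=O)c2ccc(OC)c(OC)c2)ccc1OC(=O)OCC=C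
A1 | alternative 1 | (4R)-4-benzyl-3-propanoyl-1,3-oxazolidin-2-one | CCC(=O)N1[C@H](Cc2ccccc2)COC1=O
A2 | alternative 1 | (2S,3S)-1,4-bis[(4R)-4-benzyl-2-oxo-1,3-oxazolidin-3-yl]-2,3-dimethylbutane-1,4-dione | O=C1OC[C@@H](Cc2ccccc2)N1C(=O)[C@@H](C)[C@H](C)C(=O)N1[C@H](Cc2ccccc2)COC1=O
A3 | alternative 1 | (2S,3S)-2,3-dimethylbutane-1,4-diol | OC[C@@H](C)[C@H](C)CO
A4 | alternative 2 | chloromethyl (trimethylsilyl)methyl sulfide | C[Si](C)(C)CSCCl
A5 | alternative 2 | N-[(2E)-4-(4-benzyloxy-3-methoxyphenyl)but-2-enoyl]-(2S)-bornane-10,2-sultam | CC1(C)[C@H]2CC[C@@]13CS(=O)(=O)N(C(=O)/C=C/Cc4ccc(OCc5ccccc5)c(OC)c4)[C@H]3C2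
A6 | alternative 2 | N-{[(3S,4R)-4-(4-benzyloxy-3-methoxybenzyl)thiolan-3-yl]carbonyl}-(2S)-bornane-10,2-sultam | CC1(C)[C@H]2CC[C@@]13CS(=O)(=O)N(C(=O)[C@H]4CSC[C@@H]4Cc5ccc(OCc6ccccc6)c(OC)c5)[C@H]3C2
A7 | alternative 3 | (5S)-5-(3,4-dimethoxyphenyl)-4-methyl-3-[3-methoxy-4-(triisopropylsilyloxy)benzyl]furan-2(5H)-one | COc1cc(CC3=C(C)[C@@H](OC3=O)c2ccc(OC)c(OC)c2)ccc1O[Si](C(C)C)(C(C)C)C(C)C
A8 | alternative 3 | (3R,4S,5R)-5-(3,4-dimethoxyphenyl)-4-methyl-3-[3-methoxy-4-(triisopropylsilyloxy)benzyl]oxolan-2-one | COc1cc(C[C@@H]3[C@H](C)[C@@H](OC3=O)c2ccc(OC)c(OC)c2)ccc1O[Si](C(C)C)(C(C)C)C(C)C
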